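The whole benzene ring of the chromene (C4a, C5, C6, C7, C8, C8a) is disconnected. Its hydroquinone pattern, with oxygens para at C5 and C8, the pyran oxygen O1 on C8a and the acyl group on C6 beside the C5 hydroxyl, is what a chromium carbene benzannulation produces. In one operation a methoxycarbene complex on the oxygen-bearing vinyl carbon of an enantiopure 2,2-disubstituted 3,4-dihydro-2H-pyran joins a ketal-masked butynone and one CO ligand, forming C7–C8, C5–C6 and C4a–C5 and giving the 5-hydroxy-8-methoxychroman with C2 already set. The C2 stereocentre is taken from (R)-2-methylglycidol through two copper-catalysed Grignard epoxide openings.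

Key step: step 9

Assumption: (R)-2-methylglycidol, 4-bromo-2-methylbutan-2-ol and but-3-en-1-ylmagnesium bromide (THF solution) are taken as commercial; locants such as C2, C4a and C8a are those of the chromene ring system of the target.

Step 1
Reactants: 1 4-bromo-2-methylbutan-2-ol
Product: 2 (4-bromo-2-methylbutan-2-yl)oxy(triethyl)silane
Conditions: TESOTf, 2,6-lutidine, CH2Cl2, 0 °C
Reagents that add atoms: triethylsilyl trifluoromethanesulfonate, CC[Si](CC)(CC)OS(=O)(=O)C(F)(F)F
Why: A silyl triflate with a hindered pyridine base silylates tertiary alcohols cleanly (silyl ether protection) and the primary bromide is inert under these conditions.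

Step 2
Reactants: 2 (4-bromo-2-methylbutan-2-yl)oxy(triethyl)silane; 3 (R)-2-methylglycidol
Product: 5 (2S)-2,6-dimethyl-6-(triethylsilyloxy)heptane-1,2-diol, via Grignard reagent 4 (not isolated)
Conditions: 2 (2.3 equiv), Mg, THF, 40 °C; then 3, CuI (10 mol %), THF, −40 → 0 °C
Reagents that add atoms: none
Why: Copper-catalysed Grignard opening of the epoxide at its unsubstituted CH2 terminus (SN2) breaks no bond at the quaternary carbinol carbon, so the configuration of 3 passes unchanged into 5, the first equivalent of 4 serving only to deprotonate the hydroxyl.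

Step 3
Reactants: 5 (2S)-2,6-dimethyl-6-(triethylsilyloxy)heptane-1,2-diol
Product: 7 (2S)-2-methyl-2-[4-methyl-4-(triethylsilyloxy)pentyl]oxirane, via primary tosylate 6 (not isolated)
Conditions: NaH (2.2 equiv), THF, 0 °C; TsCl (1.05 equiv), 0 °C → rt
Reagents that add atoms: none
Why: Selective sulfonylation of the primary alkoxide followed by intramolecular Williamson displacement by the tertiary alkoxide closes the epoxide without touching the C–O bond of the stereocentre.

Step 4
Reactants: 7 (2S)-2-methyl-2-[4-methyl-4-(triethylsilyloxy)pentyl]oxirane; 8 but-3-en-1-ylmagnesium bromide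
Product: 9 (6R)-6,10-dimethyl-10-(triethylsilyloxy)undec-1-en-6-ol
Conditions: 8 (1.5 equiv), CuI (10 mol %), THF, −30 → 0 °C
Reagents that add atoms: none
Why: A second copper-catalysed Grignard epoxide opening at the CH2 terminus installs the pentenyl arm, so the stereocentre is fixed only by the choice of (R)-3 and the order of the two openings.

Step 5
Reactants: 9 (6R)-6,10-dimethyl-10-(triethylsilyloxy)undec-1-en-6-ol
Product: 12 (6S)-6-methyl-6-[4-methyl-4-(triethylsilyloxy)pentyl]tetrahydro-2H-pyran-2-ol (both anomers), via ozonide 10 (not isolated), via hydroxy aldehyde 11 (not isolated)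
Conditions: O3, CH2Cl2, −78 °C; then PPh3, −78 °C → rt
Reagents that add atoms: ozone, [O-][O+]=O
Why: Ozonolysis with reductive work-up cleaves the terminal alkene to the 5-hydroxy aldehyde, which should close spontaneously to the six-membered lactol, the silyl ether and the tertiary carbinol being inert to ozone.

Step 6
Reactants: 12 (6S)-6-methyl-6-[4-methyl-4-(triethylsilyloxy)pentyl]tetrahydro-2H-pyran-2-ol
Product: 14 (2S)-2-methyl-2-[4-methyl-4-(triethylsilyloxy)pentyl]-3,4-dihydro-2H-pyran, via anomeric mesylate 13 (not isolated)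
Conditions: MsCl, Et3N, CH2Cl2, 0 °C → reflux
Reagents that add atoms: none
Why: Sulfonylation of the anomeric hydroxyl and amine-mediated elimination through the oxocarbenium ion is the standard dehydration of 2-hydroxytetrahydropyrans to cyclic enol ethers.

Step 7
Reactants: 14 (2S)-2-methyl-2-[4-methyl-4-(triethylsilyloxy)pentyl]-3,4-dihydro-2H-pyran; 15 hexacarbonylchromium Cr(CO)6
Product: 18 pentacarbonyl{methoxy[(2S)-2-methyl-2-[4-methyl-4-(triethylsilyloxy)pentyl]-3,4-dihydro-2H-pyran-6-yl]methylidene}chromium, via 6-lithiodihydropyran 16 (not isolated), via lithium acylchromate 17 (not isolated)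
Conditions: t-BuLi, THF/pentane, −78 → 0 °C; Cr(CO)6, Et2O, 0 °C → rt; then Me3OBF4, CH2Cl2, 0 °C
Reagents that add atoms: trimethyloxonium tetrafluoroborate, C[O+](C)C.F[B-](F)(F)F
Why: Deprotonation of the enol ether at the vinylic carbon next to oxygen, addition of the vinyllithium to a CO ligand and O-methylation of the acyl chromate with the oxonium salt is the Fischer synthesis of alkoxycarbene complexes, which is established for 6-lithio-3,4-dihydro-2H-pyrans.

Step 8
Reactants: 19 but-3-yn-2-one
Product: 20 2-ethynyl-2-methyl-1,3-dioxolane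
Conditions: TMSOCH2CH2OTMS, TMSOTf (cat.), CH2Cl2, −78 → −20 °C
Reagents that add atoms: 1,2-bis(trimethylsilyloxy)ethane, C[Si](C)(C)OCCO[Si](C)(C)C
Why: Aprotic silyl-triflate-catalysed ketalisation with the bis-silyl ether of ethylene glycol (Noyori conditions) masks the ynone carbonyl without conjugate addition to the triple bond.

Step 9
Reactants: 18 pentacarbonyl{methoxy[(2S)-2-methyl-2-[4-methyl-4-(triethylsilyloxy)pentyl]-3,4-dihydro-2H-pyran-6-yl]methylidene}chromium; 20 2-ethynyl-2-methyl-1,3-dioxolane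
Product: 22 (2S)-8-methoxy-2-methyl-6-(2-methyl-1,3-dioxolan-2-yl)-2-[4-methyl-4-(triethylsilyloxy)pentyl]-3,4-dihydro-2H-chromen-5-ol, via tricarbonylchromium arene complex 21 (not isolated)
Conditions: 20 (1.5 equiv), THF (0.05 M), 50 °C, Ar; then air, daylight, Et2O, rt
Reagents that add atoms: none
Why: Heating expels one carbonyl ligand, the terminal alkyne takes its place and inserts into the Cr=C bond with its CH carbon bonded to the former carbene carbon (C7–C8), and migration of CO to the new vinylcarbene gives a chromium-bound dienylketene (C5–C6), which cyclises onto the enol ether carbon C4a and enolises to the phenol, released from its Cr(CO)3 complex 21 by air and light. The closest known reaction is the Dötz benzannulation of alkenyl- and 3,4-dihydro-2H-pyran-6-yl(methoxy)carbene pentacarbonylchromium complexes with terminal alkynes, which gives 4-methoxyphenols and 5-hydroxy-8-methoxychromans. The benzene ring is closed by a thermal six-electron (disrotatory) electrocyclisation of the dienylketene, the last event of a formal [3+2+1] assembly, and it is fused to the pyran ring that is already present. No stereocentre is formed, and C2, separated from the reacting enol ether carbon by two methylene groups, keeps its configuration. Two selectivities are needed: regiochemistry of alkyne insertion, secured because the bulky ketal carbon stays away from the carbene carbon and so ends at C6 next to the new C5 hydroxyl with hydrogen at C7, and phenol formation over cyclopentannulation, favoured by chromium, the methoxy donor, an alkenyl carbene and THF at about 50 °C.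

Step 10
Reactants: 22 (2S)-8-methoxy-2-methyl-6-(2-methyl-1,3-dioxolan-2-yl)-2-[4-methyl-4-(triethylsilyloxy)pentyl]-3,4-dihydro-2H-chromen-5-ol
Product: 25 1-[(2S)-5,8-dihydroxy-2-methyl-2-[4-methyl-4-(triethylsilyloxy)pentyl]-3,4-dihydro-2H-chromen-6-yl]ethan-1-one, via acetyl phenol 23 (not isolated), via acetyl quinone 24 (not isolated)
Conditions: PPTS (0.2 equiv), MeCN/H2O 4:1, rt; then PhI(OAc)2 (1.1 equiv), 0 °C; then aq. Na2S2O4 (work-up)
Reagents that add atoms: water, O
Why: Mild acid hydrolysis of the electron-rich aryl ketal, hypervalent-iodine oxidative demethylation of the 4-methoxyphenol to the para-quinone (water attacks C8 and methanol leaves) and dithionite reduction in the work-up amount to a net O-demethylation that the tertiary silyl ether should survive.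

Step 11
Reactants: 25 1-[(2S)-5,8-dihydroxy-2-methyl-2-[4-methyl-4-(triethylsilyloxy)pentyl]-3,4-dihydro-2H-chromen-6-yl]ethan-1-one
Product: 26 1-[(2S)-5,8-bis(methoxymethoxy)-2-methyl-2-[4-methyl-4-(triethylsilyloxy)pentyl]-3,4-dihydro-2H-chromen-6-yl]ethan-1-one
Conditions: NaH (2.2 equiv), MOMCl (2.4 equiv), THF/DMF, 0 °C → rt, Ar
Reagents that add atoms: chloromethyl methyl ether, COCCl
Why: Williamson-type O-alkylation of both phenoxides (NaH is needed for the hydrogen-bonded C5 hydroxyl) masks the hydroquinone against the oxidant of the next step and the base of the condensation.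

Step 12
Reactants: 26 1-[(2S)-5,8-bis(methoxymethoxy)-2-methyl-2-[4-methyl-4-(triethylsilyloxy)pentyl]-3,4-dihydro-2H-chromen-6-yl]ethan-1-one
Product: 27 1-[(2S)-5,8-bis(methoxymethoxy)-2-methyl-2-[4-methyl-4-(triethylsilyloxy)pentyl]-2H-chromen-6-yl]ethan-1-one
Conditions: DDQ (1.3 equiv), 1,4-dioxane, reflux
Reagents that add atoms: none
Why: Quinone dehydrogenation by hydride abstraction from benzylic C4, whose cation is stabilised by O1 and the C5 ether oxygen, followed by loss of a C3 proton is the classical conversion of chromans into 2H-chromenes and leaves C2 untouched.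

Step 13
Reactants: 28 4-hydroxybenzaldehyde
Product: 29 4-(methoxymethoxy)benzaldehyde
Conditions: MOMCl, i-Pr2NEt, CH2Cl2, 0 °C → rt
Reagents that add atoms: chloromethyl methyl ether, COCCl
Why: Amine-base O-alkylation of the phenol (methoxymethyl ether protection) keeps a phenoxide from deactivating the aldehyde in the aldol condensation.

Step 14
Reactants: 27 1-[(2S)-5,8-bis(methoxymethoxy)-2-methyl-2-[4-methyl-4-(triethylsilyloxy)pentyl]-2H-chromen-6-yl]ethan-1-one; 29 4-(methoxymethoxy)benzaldehyde
Product: 31 (2E)-1-[(2S)-5,8-bis(methoxymethoxy)-2-methyl-2-[4-methyl-4-(triethylsilyloxy)pentyl]-2H-chromen-6-yl]-3-[4-(methoxymethoxy)phenyl]prop-2-en-1-one, via aldol adduct 30 (not isolated)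
Conditions: KOH (5 equiv), EtOH/H2O, rt, Ar
Reagents that add atoms: none
Why: Claisen–Schmidt condensation of the methyl ketone enolate with the non-enolisable aldehyde and E1cB dehydration of aldol 30 should give the thermodynamically preferred E enone.

Step 15
Reactants: 31 (2E)-1-[(2S)-5,8-bis(methoxymethoxy)-2-methyl-2-[4-methyl-4-(triethylsilyloxy)pentyl]-2H-chromen-6-yl]-3-[4-(methoxymethoxy)phenyl]prop-2-en-1-one
Product: 32 (2E)-1-[(2S)-5,8-dihydroxy-2-(4-hydroxy-4-methylpentyl)-2-methyl-2H-chromen-6-yl]-3-(4-hydroxyphenyl)prop-2-en-1-one (CNP0322520.1)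
Conditions: 3 M aq. HCl/MeOH 1:5, rt → 40 °C, Ar
Reagents that add atoms: none
Why: Acid-catalysed acetal exchange with methanol cleaves the three aryl methoxymethyl ethers and the tertiary triethylsilyl ether in one global deprotection that should not affect the stereocentre, the chromene or the enone.

Compound list
1 | 4-bromo-2-methylbutan-2-ol | CC(C)(O)CCBr | starting material
2 | (4-bromo-2-methylbutan-2-yl)oxy(triethyl)silane | CC[Si](CC)(CC)OC(C)(C)CCBr | intermediate
3 | (R)-2-methylglycidol, [(2R)-2-methyloxiran-2-yl]methanol | OC[C@]1(C)CO1 | starting material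
4 | [3-methyl-3-(triethylsilyloxy)butyl]magnesium bromide | CC[Si](CC)(CC)OC(C)(C)CC[Mg]Br | intermediate
5 | (2S)-2,6-dimethyl-6-(triethylsilyloxy)heptane-1,2-diol | CC(C)(O[Si](CC)(CC)CC)CCC[C@@](O)(C)CO | intermediate
6 | (2S)-2-hydroxy-2,6-dimethyl-6-(triethylsilyloxy)heptyl 4-methylbenzenesulfonate | CC(C)(O[Si](CC)(CC)CC)CCC[C@@](O)(C)COS(=O)(=O)c1ccc(C)cc1 | intermediate
7 | (2S)-2-methyl-2-[4-methyl-4-(triethylsilyloxy)pentyl]oxirane | CC(C)(O[Si](CC)(CC)CC)CCC[C@@]1(C)CO1 | intermediate
8 | but-3-en-1-ylmagnesium bromide | C=CCC[Mg]Br | starting material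
9 | (6R)-6,10-dimethyl-10-(triethylsilyloxy)undec-1-en-6-ol | CC(C)(O[Si](CC)(CC)CC)CCC[C@@](O)(C)CCCC=C | intermediate
10 | (4S)-4,8-dimethyl-1-(1,2,4-trioxolan-3-yl)-8-(triethylsilyloxy)nonan-4-ol (ozonide of 9, trioxolane carbon unassigned) | CC(C)(O[Si](CC)(CC)CC)CCC[C@@](O)(C)CCCC1OCOO1 | intermediate
11 | (5S)-5-hydroxy-5,9-dimethyl-9-(triethylsilyloxy)decanal | CC(C)(O[Si](CC)(CC)CC)CCC[C@@](O)(C)CCCC=O | intermediate
12 | (6S)-6-methyl-6-[4-methyl-4-(triethylsilyloxy)pentyl]tetrahydro-2H-pyran-2-ol (both anomers) | CC(C)(O[Si](CC)(CC)CC)CCC[C@@]1(C)CCCC(O)O1 | intermediate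
13 | (6S)-6-methyl-6-[4-methyl-4-(triethylsilyloxy)pentyl]tetrahydro-2H-pyran-2-yl methanesulfonate | CC(C)(O[Si](CC)(CC)CC)CCC[C@@]1(C)CCCC(OS(C)(=O)=O)O1 | intermediate
14 | (2S)-2-methyl-2-[4-methyl-4-(triethylsilyloxy)pentyl]-3,4-dihydro-2H-pyran | CC(C)(O[Si](CC)(CC)CC)CCC[C@@]1(C)CCC=CO1 | intermediate
15 | hexacarbonylchromium, Cr(CO)6 | [C-]#[O+].[C-]#[O+].[C-]#[O+].[C-]#[O+].[C-]#[O+].[C-]#[O+].[Cr] | starting material
16 | {(2S)-2-methyl-2-[4-methyl-4-(triethylsilyloxy)pentyl]-3,4-dihydro-2H-pyran-6-yl}lithium | CC(C)(O[Si](CC)(CC)CC)CCC[C@@]1(C)CCC=C([Li])O1 | intermediate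
17 | lithium pentacarbonyl{[(2S)-2-methyl-2-[4-methyl-4-(triethylsilyloxy)pentyl]-3,4-dihydro-2H-pyran-6-yl]carbonyl}chromate | [Li+].CC(C)(O[Si](CC)(CC)CC)CCC[C@@]1(C)CCC=C(O1)C([O-])=[Cr](=C=O)(=C=O)(=C=O)(=C=O)=C=O | intermediate
18 | pentacarbonyl{methoxy[(2S)-2-methyl-2-[4-methyl-4-(triethylsilyloxy)pentyl]-3,4-dihydro-2H-pyran-6-yl]methylidene}chromium | CC(C)(O[Si](CC)(CC)CC)CCC[C@@]1(C)CCC=C(O1)C(OC)=[Cr](=C=O)(=C=O)(=C=O)(=C=O)=C=O | intermediate
19 | but-3-yn-2-one | C#CC(C)=O | starting material
20 | 2-ethynyl-2-methyl-1,3-dioxolane | C#CC1(C)OCCO1 | intermediate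
21 | tricarbonylchromium η6-arene complex of 22 (metal fragment written as a separate component) | CC(C)(O[Si](CC)(CC)CC)CCC[C@@]1(C)CCc2c(O)c(C3(C)OCCO3)cc(OC)c2O1.O=C=[Cr](=C=O)=C=O | intermediate
22 | (2S)-8-methoxy-2-methyl-6-(2-methyl-1,3-dioxolan-2-yl)-2-[4-methyl-4-(triethylsilyloxy)pentyl]-3,4-dihydro-2H-chromen-5-ol | CC(C)(O[Si](CC)(CC)CC)CCC[C@@]1(C)CCc2c(O)c(C3(C)OCCO3)cc(OC)c2O1 | intermediate
23 | 1-[(2S)-5-hydroxy-8-methoxy-2-methyl-2-[4-methyl-4-(triethylsilyloxy)pentyl]-3,4-dihydro-2H-chromen-6-yl]ethan-1-one | CC(C)(O[Si](CC)(CC)CC)CCC[C@@]1(C)CCc2c(O)c(C(C)=O)cc(OC)c2O1 | intermediate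
24 | (2S)-6-acetyl-2-methyl-2-[4-methyl-4-(triethylsilyloxy)pentyl]-3,4-dihydro-2H-chromene-5,8-dione | CC(C)(O[Si](CC)(CC)CC)CCC[C@@]1(C)CCC2=C(O1)C(=O)C=C(C(C)=O)C2=O | intermediate
25 | 1-[(2S)-5,8-dihydroxy-2-methyl-2-[4-methyl-4-(triethylsilyloxy)pentyl]-3,4-dihydro-2H-chromen-6-yl]ethan-1-one | CC(C)(O[Si](CC)(CC)CC)CCC[C@@]1(C)CCc2c(O)c(C(C)=O)cc(O)c2O1 | intermediate
26 | 1-[(2S)-5,8-bis(methoxymethoxy)-2-methyl-2-[4-methyl-4-(triethylsilyloxy)pentyl]-3,4-dihydro-2H-chromen-6-yl]ethan-1-one | CC(C)(O[Si](CC)(CC)CC)CCC[C@@]1(C)CCc2c(OCOC)c(C(C)=O)cc(OCOC)c2O1 | intermediate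
27 | 1-[(2S)-5,8-bis(methoxymethoxy)-2-methyl-2-[4-methyl-4-(triethylsilyloxy)pentyl]-2H-chromen-6-yl]ethan-1-one | CC(C)(O[Si](CC)(CC)CC)CCC[C@@]1(C)C=Cc2c(OCOC)c(C(C)=O)cc(OCOC)c2O1 | intermediate
28 | 4-hydroxybenzaldehyde | O=Cc1ccc(O)cc1 | starting material
29 | 4-(methoxymethoxy)benzaldehyde | COCOc1ccc(C=O)cc1 | intermediate
30 | 1-[(2S)-5,8-bis(methoxymethoxy)-2-methyl-2-[4-methyl-4-(triethylsilyloxy)pentyl]-2H-chromen-6-yl]-3-hydroxy-3-[4-(methoxymethoxy)phenyl]propan-1-one (both carbinol epimers) | CC(C)(O[Si](CC)(CC)CC)CCC[C@@]1(C)C=Cc2c(OCOC)c(C(=O)CC(O)c3ccc(OCOC)cc3)cc(OCOC)c2O1 | intermediate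
31 | (2E)-1-[(2S)-5,8-bis(methoxymethoxy)-2-methyl-2-[4-methyl-4-(triethylsilyloxy)pentyl]-2H-chromen-6-yl]-3-[4-(methoxymethoxy)phenyl]prop-2-en-1-one | CC(C)(O[Si](CC)(CC)CC)CCC[C@@]1(C)C=Cc2c(OCOC)c(C(=O)/C=C/c3ccc(OCOC)cc3)cc(OCOC)c2O1 | intermediate
32 | (2E)-1-[(2S)-5,8-dihydroxy-2-(4-hydroxy-4-methylpentyl)-2-methyl-2H-chromen-6-yl]-3-(4-hydroxyphenyl)prop-2-en-1-one (CNP0322520.1) | CC(C)(O)CCC[C@@]1(C)C=Cc2c(O)c(C(=O)/C=C/c3ccc(O)cc3)cc(O)c2O1 | target

Total step count: 15 steps.
Longest linear sequence: 13 steps (steps 1–7, 9–12, 14 and 15; 1 → 2 → 5 → 7 → 9 → 12 → 14 → 18 → 22 → 25 → 26 → 27 → 31 → 32). Steps 8 and 13 are side branches.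

Steps most likely to fail

Step 9 (benzannulation). After alkyne insertion the vinylcarbene may fail to take up CO, or a ketal oxygen may trap the chromium-bound ketene, so that cyclopentannulation or lactone-type products form in place of the phenol. The acid-labile benzylic ketal may also ionise on the Lewis acidic metal or on silica. The fallback carries the acetyl carbons through the annulation as a hydrocarbon and reveals the ketone afterwards by alkene cleavage. It sets out from carbene complex 18, which would be heated with commercial 2-methylbut-1-en-3-yne F1 under the conditions and air work-up of step 9. Conjugated enynes react at the triple bond with the same regiochemistry, so the 6-isopropenyl phenol F2 is expected. A two-stage Lemieux–Johnson cleavage (OsO4 cat., NMO, acetone/H2O, to the diol F3; then NaIO4 on silica, CH2Cl2) should convert the isopropenyl group into the acetyl group of 23. The route is rejoined at 23, at the oxidation stage of step 10. Should periodate also oxidise the ring, the result would be quinone 24, the next intermediate of that step.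

Step 12 (dehydrogenation). Electron transfer from the trioxygenated ring to DDQ may outrun hydride abstraction at C4 and lead to oxidative loss of a methoxymethyl group and quinone formation. The acetyl group may also slow the hydride abstraction until decomposition competes. The fallback moves the dehydrogenation to the methyl ether stage, before the hydroquinone is unveiled. It sets out from 23, isolated by stopping step 10 after the PPTS hydrolysis. Hydrogen-bonded ortho-hydroxyacetyl chromans carrying methoxy groups are a classical substrate type for DDQ (dioxane, reflux), a methyl ether cannot be split off under anhydrous conditions, and both conceivable pathways (hydride loss from C4, or phenol oxidation to the ortho-quinone methide and tautomerisation) lead to the chromene F4. Oxidative demethylation with PhI(OAc)2 in MeCN/H2O should then give the chromene quinone F5, and dithionite in the work-up the chromene hydroquinone F6. Bis-protection with NaH and MOMCl as in step 11 gives 27, where the route is rejoined.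

Step 10 (ketal hydrolysis, oxidative demethylation, reduction). The hydrogen-bonded, acyl-deactivated phenol 23 may oxidise sluggishly, and the strongly electrophilic acetyl quinone 24 may add water or be oxidised further before the reductive work-up reaches it. The fallback keeps the carbonyl masked so that no acylquinone is formed. It sets out from 22, which is oxidised directly with PhI(OAc)2 (MeCN/H2O, 0 °C, solid NaHCO3) to the ketal quinone F7, and dithionite in the work-up should give the ketal hydroquinone F8. Neither hydroxyl is hydrogen-bonded to a carbonyl at this stage, so NaH and MOMCl should give the bis(methoxymethyl) ether F9 readily. The ketal, which sits on an electron-rich ring, is then hydrolysed selectively (PPTS, acetone/H2O, rt) in the presence of the aryl acetals and the tertiary silyl ether. This gives 26, where the route is rejoined at the cost of one extra step.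

Further compounds
F1 | step 9 | 2-methylbut-1-en-3-yne | C=C(C)C#C
F2 | step 9 | (2S)-8-methoxy-2-methyl-2-[4-methyl-4-(triethylsilyloxy)pentyl]-6-(prop-1-en-2-yl)-3,4-dihydro-2H-chromen-5-ol | CC(C)(O[Si](CC)(CC)CC)CCC[C@@]1(C)CCc2c(O)c(C(C)=C)cc(OC)c2O1
F3 | step 9 | 2-[(2S)-5-hydroxy-8-methoxy-2-methyl-2-[4-methyl-4-(triethylsilyloxy)pentyl]-3,4-dihydro-2H-chromen-6-yl]propane-1,2-diol (both carbinol epimers) | CC(C)(O[Si](CC)(CC)CC)CCC[C@@]1(C)CCc2c(O)c(C(C)(O)CO)cc(OC)c2O1
F4 | step 12 | 1-[(2S)-5-hydroxy-8-methoxy-2-methyl-2-[4-methyl-4-(triethylsilyloxy)pentyl]-2H-chromen-6-yl]ethan-1-one | CC(C)(O[Si](CC)(CC)CC)CCC[C@@]1(C)C=Cc2c(O)c(C(C)=O)cc(OC)c2O1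
F5 | step 12 | (2S)-6-acetyl-2-methyl-2-[4-methyl-4-(triethylsilyloxy)pentyl]-2H-chromene-5,8-dione | CC(C)(O[Si](CC)(CC)CC)CCC[C@@]1(C)C=CC2=C(O1)C(=O)C=C(C(C)=O)C2=O
F6 | step 12 | 1-[(2S)-5,8-dihydroxy-2-methyl-2-[4-methyl-4-(triethylsilyloxy)pentyl]-2H-chromen-6-yl]ethan-1-one | CC(C)(O[Si](CC)(CC)CC)CCC[C@@]1(C)C=Cc2c(O)c(C(C)=O)cc(O)c2O1
F7 | step 10 | (2S)-2-methyl-6-(2-methyl-1,3-dioxolan-2-yl)-2-[4-methyl-4-(triethylsilyloxy)pentyl]-3,4-dihydro-2H-chromene-5,8-dione | CC(C)(O[Si](CC)(CC)CC)CCC[C@@]1(C)CCC2=C(O1)C(=O)C=C(C3(C)OCCO3)C2=O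
F8 | step 10 | (2S)-2-methyl-6-(2-methyl-1,3-dioxolan-2-yl)-2-[4-methyl-4-(triethylsilyloxy)pentyl]-3,4-dihydro-2H-chromene-5,8-diol | CC(C)(O[Si](CC)(CC)CC)CCC[C@@]1(C)CCc2c(O)c(C3(C)OCCO3)cc(O)c2O1
F9 | step 10 | triethyl{[5-[(2S)-5,8-bis(methoxymethoxy)-2-methyl-6-(2-methyl-1,3-dioxolan-2-yl)-3,4-dihydro-2H-chromen-2-yl]-2-methylpentan-2-yl]oxy}silane | CC(C)(O[Si](CC)(CC)CC)CCC[C@@]1(C)CCc2c(OCOC)c(C3(C)OCCO3)cc(OCOC)c2O1
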